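**Retrosynthetic overview**
1. Target 12 ⇒ six-fold O-demethylation of hexamethyl ether 11 ⇒ α-methylenation of deoxybenzoin 9.
2. 9 ⇒ C7 Friedel–Crafts acylation of benzofuran 6 with 4-methoxyphenylacetic acid 7.
3. 6 ⇒ key step, C3–C3a bond by iodine(III) umpolung: the α-carbon of a β-aryloxy enone is turned into an enolonium equivalent and joined to the ortho carbon of its own electron-rich aryloxy ring (both carbons natively nucleophilic).
4. The β-aryloxy enone 5 ⇒ oxa-Michael addition of 3,5-dimethoxyphenol 4 to ynone 3 (same pot); 3 ⇒ acyl Sonogashira coupling of 1 with 2.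
5. Ring order: all benzene rings are bought; the furan is the only ring made (O1–C2 first, then C3–C3a).

Assumption: the target has no stereocentre and no stereogenic double bond, so it is achiral and no stereocontrol is needed; the E/Z geometry of transient 5 and the racemic centre of transient 10 are both erased in the same step.

**Step 1**
Reactants: 1 1-ethynyl-4-methoxybenzene; 2 2,4-dimethoxybenzoyl chloride
Product: 3 1-(2,4-dimethoxyphenyl)-3-(4-methoxyphenyl)prop-2-yn-1-one
Conditions: PdCl2(PPh3)2 (2 mol %), CuI (4 mol %), Et3N (1.5 equiv), THF, rt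
Reagents that add atoms: none
Why: Acyl Sonogashira coupling: Pd(0) inserts into the aroyl C–Cl bond and the copper acetylide transmetallates, giving the ynone with the aryl ethers untouched; no stereocentre.

**Step 2**
Reactants: 3 1-(2,4-dimethoxyphenyl)-3-(4-methoxyphenyl)prop-2-yn-1-one; 4 3,5-dimethoxyphenol
Product: 6 (2,4-dimethoxyphenyl)[4,6-dimethoxy-2-(4-methoxyphenyl)-1-benzofuran-3-yl]methanone, via aryloxy enone 5 (not isolated)
Conditions: Cs2CO3 (10 mol %), MeCN, 40 °C; then HFIP, PhI(OAc)2 (1.1 equiv), −20 → 0 °C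
Reagents that add atoms: none
Why: Proposed new method: phenoxide oxa-Michael addition to the ynone gives the push–pull enol ether 5 (E/Z irrelevant), whose α-carbon attacks HFIP-activated PhI(OAc)2 to give an α-(phenyl-λ3-iodanyl) oxocarbenium ion, i.e. an enolonium equivalent; the tethered 3,5-dimethoxyphenoxy ring (two equivalent ortho carbons, each ortho/para to OMe) displaces PhI in a 5-exo Friedel–Crafts closure and two proton losses aromatise the furan, so two natively nucleophilic carbons are joined and the tether fixes the regiochemistry (C2 aryl, C3 aroyl, 4,6-dimethoxy); the closest known reaction types are the PhI(OAc)2-mediated oxidative C–C cyclisation of N-aryl enaminones to 3-acylindoles and the iodine(III) enolonium α-arylation of ketones with electron-rich arenes; no stereocentre.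

**Step 3**
Reactants: 6 (2,4-dimethoxyphenyl)[4,6-dimethoxy-2-(4-methoxyphenyl)-1-benzofuran-3-yl]methanone; 7 4-methoxyphenylacetic acid
Product: 9 1-[3-(2,4-dimethoxybenzoyl)-4,6-dimethoxy-2-(4-methoxyphenyl)-1-benzofuran-7-yl]-2-(4-methoxyphenyl)ethan-1-one, via mixed anhydride 8 (not isolated)
Conditions: 7 (1.5 equiv), (CF3CO)2O (1.5 equiv), CH2Cl2, 0 °C; then 6, 85 % H3PO4 (cat.), 0 °C → rt
Reagents that add atoms: none
Why: Friedel–Crafts acylation through the mixed anhydride 8 (the electron-richer acyl half is transferred): attack occurs at C7 (ortho to O1 and 6-OMe, para to 4-OMe) and not at C5, which is flanked by two methoxy groups with the 4-OMe pushed toward it by the peri aroyl group, in line with the known C7 selectivity of 2,3-disubstituted 4,6-dimethoxybenzofurans; no stereocentre.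

**Step 4**
Reactants: 9 1-[3-(2,4-dimethoxybenzoyl)-4,6-dimethoxy-2-(4-methoxyphenyl)-1-benzofuran-7-yl]-2-(4-methoxyphenyl)ethan-1-one
Product: 11 1-[3-(2,4-dimethoxybenzoyl)-4,6-dimethoxy-2-(4-methoxyphenyl)-1-benzofuran-7-yl]-2-(4-methoxyphenyl)prop-2-en-1-one, via Mannich base 10 (not isolated)
Conditions: CH2(NMe2)2 (3 equiv), Ac2O (4 equiv), THF, 65 °C
Reagents that add atoms: bis(dimethylamino)methane, CN(C)CN(C)C
Why: Mannich condensation of the benzylic ketone enol with in situ N,N-dimethylmethyleneiminium acetate gives β-amino ketone 10 (racemic, transient), whose N-acetylation triggers E1cB β-elimination to the 1,1-disubstituted enone (α-methylenation); no free OH is present that could close to an isoflavanone.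

**Step 5**
Reactants: 11 1-[3-(2,4-dimethoxybenzoyl)-4,6-dimethoxy-2-(4-methoxyphenyl)-1-benzofuran-7-yl]-2-(4-methoxyphenyl)prop-2-en-1-one
Product: 12 1-[3-(2,4-dihydroxybenzoyl)-4,6-dihydroxy-2-(4-hydroxyphenyl)-1-benzofuran-7-yl]-2-(4-hydroxyphenyl)prop-2-en-1-one
Conditions: BBr3 (12 equiv), CH2Cl2, −78 → 0 °C (rt if needed); ice–water quench, EtOAc, pH 5 acetate-buffer wash, no basic work-up
Reagents that add atoms: none
Why: BBr3 Lewis-acid ether cleavage removes all six methyl ethers (those ortho/peri to carbonyls first, by chelation) while the enone, which has no free ortho position for Nazarov closure, is retained; any bromide adduct (β-bromo ketone) re-eliminates on the weakly acidic buffered work-up, which also avoids phenoxide-triggered oxa-Michael closure to the isoflavanone; no stereocentre.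

**Compound list**
1 | 1-ethynyl-4-methoxybenzene (4-ethynylanisole) | C#Cc1ccc(OC)cc1 | starting material
2 | 2,4-dimethoxybenzoyl chloride | COc1ccc(C(=O)Cl)c(OC)c1 | starting material
3 | 1-(2,4-dimethoxyphenyl)-3-(4-methoxyphenyl)prop-2-yn-1-one | COc1ccc(cc1)C#CC(=O)c1ccc(OC)cc1OC | intermediate
4 | 3,5-dimethoxyphenol | COc1cc(O)cc(OC)c1 | starting material
5 | (Z)-3-(3,5-dimethoxyphenoxy)-1-(2,4-dimethoxyphenyl)-3-(4-methoxyphenyl)prop-2-en-1-one | COc1ccc(cc1)/C(Oc1cc(OC)cc(OC)c1)=C/C(=O)c1ccc(OC)cc1OC | intermediate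
6 | (2,4-dimethoxyphenyl)[4,6-dimethoxy-2-(4-methoxyphenyl)-1-benzofuran-3-yl]methanone | COc1ccc(cc1)-c1oc2cc(OC)cc(OC)c2c1C(=O)c1ccc(OC)cc1OC | intermediate
7 | 4-methoxyphenylacetic acid | COc1ccc(CC(=O)O)cc1 | starting material
8 | (4-methoxyphenyl)acetic trifluoroacetic anhydride | COc1ccc(CC(=O)OC(=O)C(F)(F)F)cc1 | intermediate
9 | 1-[3-(2,4-dimethoxybenzoyl)-4,6-dimethoxy-2-(4-methoxyphenyl)-1-benzofuran-7-yl]-2-(4-methoxyphenyl)ethan-1-one | COc1ccc(CC(=O)c2c(OC)cc(OC)c3c(C(=O)c4ccc(OC)cc4OC)c(-c4ccc(OC)cc4)oc23)cc1 | intermediate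
10 | rac-1-[3-(2,4-dimethoxybenzoyl)-4,6-dimethoxy-2-(4-methoxyphenyl)-1-benzofuran-7-yl]-3-(dimethylamino)-2-(4-methoxyphenyl)propan-1-one | CN(C)CC(C(=O)c1c(OC)cc(OC)c2c(C(=O)c3ccc(OC)cc3OC)c(-c3ccc(OC)cc3)oc12)c1ccc(OC)cc1 | intermediate
11 | 1-[3-(2,4-dimethoxybenzoyl)-4,6-dimethoxy-2-(4-methoxyphenyl)-1-benzofuran-7-yl]-2-(4-methoxyphenyl)prop-2-en-1-one | C=C(C(=O)c1c(OC)cc(OC)c2c(C(=O)c3ccc(OC)cc3OC)c(-c3ccc(OC)cc3)oc12)c1ccc(OC)cc1 | intermediate
12 | 1-[3-(2,4-dihydroxybenzoyl)-4,6-dihydroxy-2-(4-hydroxyphenyl)-1-benzofuran-7-yl]-2-(4-hydroxyphenyl)prop-2-en-1-one | C=C(C(=O)c1c(O)cc(O)c2c(C(=O)c3ccc(O)cc3O)c(-c3ccc(O)cc3)oc12)c1ccc(O)cc1 | target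

**Step count**
Total steps: 5. Longest linear sequence: 5 (1 + 2 → 3 → 6 → 9 → 11 → 12).

**Three steps most likely to fail**

Step 2 (key oxidative closure). The iodine(III) reagent may instead attack the trioxygenated ring at the position para to oxygen, over-oxidise product 6, or the acid formed may close 5 to a benzopyrylium salt. The fallback sets out from 4 and returns at 6, making the C3–C3a bond first and intermolecularly. Claisen condensation of 2',4'-dimethoxyacetophenone with methyl 4-methoxybenzoate (NaH, THF, reflux) gives 1-(2,4-dimethoxyphenyl)-3-(4-methoxyphenyl)propane-1,3-dione F1. FeCl3·6H2O (10 mol %) and (t-BuO)2 in DCE at 100 °C then couple the iron-bound diketonate oxidatively with the ortho carbon of 4, giving 2-(2-hydroxy-4,6-dimethoxyphenyl)-1-(2,4-dimethoxyphenyl)-3-(4-methoxyphenyl)propane-1,3-dione F2, which is not isolated. Its phenol oxygen condenses in the same pot onto the less hindered, more electrophilic 4-methoxybenzoyl carbonyl to give 6. The isomeric closure product and any para-coupled phenol (base-extractable) would have to be separated.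

Step 3 (C7 acylation). Some C5 acylation, or decarbonylative benzylation by the arylacetyl cation, could erode the yield. The fallback sets out from 4 and returns at 9, carrying the acyl group in on the phenol so that the tether dictates its position. BF3·OEt2-mediated ortho-acylation of 4 with acid 7 (85 °C) gives 1-(2-hydroxy-4,6-dimethoxyphenyl)-2-(4-methoxyphenyl)ethan-1-one F3. Its chelated phenol is added to ynone 3 (Cs2CO3 cat., MeCN, 50 °C) to give (Z)-3-{3,5-dimethoxy-2-[(4-methoxyphenyl)acetyl]phenoxy}-1-(2,4-dimethoxyphenyl)-3-(4-methoxyphenyl)prop-2-en-1-one F4. The iodine(III) closure of step 2 can then only engage the single free ortho carbon, which gives 9 with the acyl group necessarily at C7.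

Step 5 (BBr3 on the enone). Bromide or HBr conjugate addition, oligomerisation of the aryl vinyl ketone, or closure of 12 to the isoflavanone during work-up are the dangers. The fallback sets out from 9 and returns at 12, keeping the enone masked through the demethylation. Eschenmoser's salt (CH2=NMe2+ I−, MeCN, 60 °C) without acetic anhydride stops at the Mannich base 10, isolated as its hydriodide. BBr3 on this salt, where no enone is present, gives rac-1-[3-(2,4-dihydroxybenzoyl)-4,6-dihydroxy-2-(4-hydroxyphenyl)-1-benzofuran-7-yl]-3-(dimethylamino)-2-(4-hydroxyphenyl)propan-1-one F5 as its hydrobromide. Warming F5 at pH 5 (NaOAc/AcOH, aqueous dioxane, 50 °C) eliminates dimethylamine by retro-Michael reaction and gives 12 without exposing the enone to BBr3 or to phenoxide.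

**Further compounds**
F1 | step 2 | 1-(2,4-dimethoxyphenyl)-3-(4-methoxyphenyl)propane-1,3-dione | COc1ccc(cc1)C(=O)CC(=O)c1ccc(OC)cc1OC
F2 | step 2 | 2-(2-hydroxy-4,6-dimethoxyphenyl)-1-(2,4-dimethoxyphenyl)-3-(4-methoxyphenyl)propane-1,3-dione | COc1ccc(cc1)C(=O)C(c1c(O)cc(OC)cc1OC)C(=O)c1ccc(OC)cc1OC
F3 | step 3 | 1-(2-hydroxy-4,6-dimethoxyphenyl)-2-(4-methoxyphenyl)ethan-1-one | COc1ccc(CC(=O)c2c(O)cc(OC)cc2OC)cc1
F4 | step 3 | (Z)-3-{3,5-dimethoxy-2-[(4-methoxyphenyl)acetyl]phenoxy}-1-(2,4-dimethoxyphenyl)-3-(4-methoxyphenyl)prop-2-en-1-one | COc1ccc(cc1)/C(Oc1cc(OC)cc(OC)c1C(=O)Cc1ccc(OC)cc1)=C/C(=O)c1ccc(OC)cc1OC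
F5 | step 5 | rac-1-[3-(2,4-dihydroxybenzoyl)-4,6-dihydroxy-2-(4-hydroxyphenyl)-1-benzofuran-7-yl]-3-(dimethylamino)-2-(4-hydroxyphenyl)propan-1-one | CN(C)CC(C(=O)c1c(O)cc(O)c2c(C(=O)c3ccc(O)cc3O)c(-c3ccc(O)cc3)oc12)c1ccc(O)cc1
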